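**Retrosynthetic overview**
1. The C8' alcohol comes from an ester; C11=C12 is cut by a Wittig reaction between a ring-bearing C15 hydroxy phosphonium salt and a C15 polyene aldehyde ester (C10 dialdehyde + C5 phosphonate, HWE).
2. The C3 carbinol comes from the ring enone by catalyst-controlled transfer hydrogenation; the phosphonium group comes from the primary dienylic alcohol.
3. The C6 stereocentre (the first one) comes from an achiral β,γ-unsaturated 3-oxo trienol by an amine-catalysed enantioselective 1,3-proton shift (key step).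
4. C6–C7 is cut by a Stille coupling of an achiral 4-oxocyclohexenyl triflate with a dienylstannane made from an enynol.
5. Rings: the only ring is bought intact as 4-oxoisophorone and no ring is formed; the triflate arises from it by conjugate reduction and enolate trapping.

Assumption: 4-oxoisophorone, (E)-3-methylpent-2-en-4-yn-1-ol, the C10 dialdehyde and the C5 phosphonate ester are taken as commercial building blocks.

Carotenoid numbering (C1–C6 ring, C7–C15, C15'–C8') is used in the explanations. The target is (3S,6R)-3-hydroxy-8'-apo-ε-caroten-8'-ol, with the 3-OH and the C6 side chain cis.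

**Step 1**
Reactants: 1 4-oxoisophorone (2,6,6-trimethylcyclohex-2-ene-1,4-dione)
Product: 3 2,6,6-trimethyl-4-oxocyclohex-1-en-1-yl trifluoromethanesulfonate, via lithium enolate 2 (not isolated)
Conditions: LiBH(s-Bu)3 (1.05 equiv), THF, −78 °C; then PhNTf2 (1.1 equiv), −78 → 0 °C; aq. NH4Cl
Reagents that add atoms: lithium tri-sec-butylborohydride (hydride, and the lithium of 2), [Li+].CCC(C)[BH-](C(C)CC)C(C)CC; N-phenylbis(trifluoromethanesulfonimide) (SO2CF3), O=S(=O)(N(c1ccccc1)S(=O)(=O)C(F)(F)F)C(F)(F)F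
Why: Conjugate reduction of the ene-dione by the bulky borohydride at the unsubstituted alkene carbon gives only the tetrasubstituted enolate of the hindered carbonyl, which is O-sulfonylated (enolate triflation) before proton transfer, so the product has no stereocentre.

**Step 2**
Reactants: 4 (2E)-3-methylpent-2-en-4-yn-1-ol
Product: 5 (2E,4E)-3-methyl-5-(tributylstannyl)penta-2,4-dien-1-ol
Conditions: Bu3SnH (1.3 equiv), AIBN (5 mol%), toluene, 85 °C
Reagents that add atoms: tributyltin hydride, CCCC[SnH](CCCC)CCCC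
Why: Radical hydrostannation of the terminal alkyne puts tin on the terminal carbon and equilibrates to the (E)-alkenylstannane through reversible stannyl radical addition, leaving the (2E) alkene untouched.

**Step 3**
Reactants: 3 2,6,6-trimethyl-4-oxocyclohex-1-en-1-yl trifluoromethanesulfonate; 5 (2E,4E)-3-methyl-5-(tributylstannyl)penta-2,4-dien-1-ol
Product: 6 4-[(1E,3E)-5-hydroxy-3-methylpenta-1,3-dien-1-yl]-3,5,5-trimethylcyclohex-3-en-1-one
Conditions: Pd2(dba)3 (2.5 mol%), AsPh3 (20 mol%), NMP, 45 °C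
Reagents that add atoms: none
Why: Stille cross-coupling of the hindered cyclohexenyl triflate with the alkenylstannane forms C6–C7 with retention of both alkene geometries under neutral conditions that do not move the β,γ double bond.

**Step 4**
Reactants: 6 4-[(1E,3E)-5-hydroxy-3-methylpenta-1,3-dien-1-yl]-3,5,5-trimethylcyclohex-3-en-1-one
Product: 7 (4R)-4-[(1E,3E)-5-hydroxy-3-methylpenta-1,3-dien-1-yl]-3,5,5-trimethylcyclohex-2-en-1-one
Conditions: 9-amino-9-deoxy-epi-quinine or 9-amino-9-deoxy-epi-quinidine (10 mol%, the one pseudo-enantiomer that gives 7), 2-fluorobenzoic acid (20 mol%), toluene, 0 °C, stopped at full conversion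
Reagents that add atoms: none
Why: Proposed new method: the primary amine condenses with the C3 ketone, the quinuclidine removes the doubly activated C4 proton to give a ring dienamine, and the chiral quinuclidinium returns the proton suprafacially to one face of C6, so that iminium hydrolysis releases the conjugated enone with the (R) centre; protonation at C6 is preferred over sites further along the triene because the tethered acid reaches only the γ-carbon, and the shift is driven by enone conjugation and relief of strain in the tetrasubstituted ring alkene; the closest known reaction type is the cinchona primary amine catalysed enantioselective β,γ to α,β isomerisation of simple cyclohex-3-enones (biomimetic 1,3-proton transfer), not yet shown for a tetrasubstituted, triene-conjugated alkene that gives a doubly allylic stereocentre next to a quaternary carbon.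

**Step 5**
Reactants: 7 (4R)-4-[(1E,3E)-5-hydroxy-3-methylpenta-1,3-dien-1-yl]-3,5,5-trimethylcyclohex-2-en-1-one
Product: 9 [(2E,4E)-3-methyl-5-[(1R)-2,6,6-trimethyl-4-oxocyclohex-2-en-1-yl]penta-2,4-dien-1-yl]triphenylphosphonium bromide, via allylic bromide 8 (not isolated)
Conditions: CBr4 (1.1 equiv), PPh3 (1.1 equiv), CH2Cl2, −20 °C; then PPh3 (1.2 equiv), MeCN, 25 °C
Reagents that add atoms: triphenylphosphine, c1ccc(cc1)P(c1ccccc1)c1ccccc1; carbon tetrabromide, BrC(Br)(Br)Br
Why: Appel bromination of the only hydroxyl followed by SN2 quaternisation of PPh3 gives the allylic phosphonium salt under neutral conditions that neither enolise the enone towards C6 nor scramble the diene geometry.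

**Step 6**
Reactants: 9 [(2E,4E)-3-methyl-5-[(1R)-2,6,6-trimethyl-4-oxocyclohex-2-en-1-yl]penta-2,4-dien-1-yl]triphenylphosphonium bromide
Product: 10 [(2E,4E)-5-[(1R,4S)-4-hydroxy-2,6,6-trimethylcyclohex-2-en-1-yl]-3-methylpenta-2,4-dien-1-yl]triphenylphosphonium bromide
Conditions: RuCl[(S,S)-TsDPEN](p-cymene) (1 mol%), HCO2H/Et3N (5:2), CH2Cl2, 25 °C
Reagents that add atoms: none
Why: Noyori–Ikariya asymmetric transfer hydrogenation reduces the β,β-disubstituted enone 1,2 under catalyst control, the (S,S) catalyst treating the alkenyl side of the carbonyl like the aryl group of an aryl ketone and so giving the (S) carbinol, cis to the C6 side chain, while the buffered acidic medium leaves the phosphonium group and C6 untouched.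

**Step 7**
Reactants: 11 (2E,4E,6E)-2,7-dimethylocta-2,4,6-trienedial (2.5 equiv); 12 ethyl (2E)-4-(diethoxyphosphoryl)-2-methylbut-2-enoate
Product: 13 ethyl (2E,4E,6E,8E,10E)-2,6,11-trimethyl-12-oxododeca-2,4,6,8,10-pentaenoate
Conditions: NaOEt (1.0 equiv) added to both components, EtOH/CH2Cl2, 0 °C; aq. NH4Cl
Reagents that add atoms: none
Why: Horner–Wadsworth–Emmons olefination with the vinylogous stabilised phosphonate is (E)-selective and stops at mono-condensation because the dialdehyde is in excess and the product aldehyde is less electrophilic.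

**Step 8**
Reactants: 10 [(2E,4E)-5-[(1R,4S)-4-hydroxy-2,6,6-trimethylcyclohex-2-en-1-yl]-3-methylpenta-2,4-dien-1-yl]triphenylphosphonium bromide; 13 ethyl (2E,4E,6E,8E,10E)-2,6,11-trimethyl-12-oxododeca-2,4,6,8,10-pentaenoate
Product: 15 ethyl (2E,4E,6E,8E,10E,12E,14E,16E)-17-[(1R,4S)-4-hydroxy-2,6,6-trimethylcyclohex-2-en-1-yl]-2,6,11,15-tetramethylheptadeca-2,4,6,8,10,12,14,16-octaenoate, via 12Z ester 14 (not isolated)
Conditions: NaOEt (1.2 equiv), EtOH/CH2Cl2, −10 → 25 °C; then heptane, 95 °C
Reagents that add atoms: none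
Why: Wittig olefination of the semi-stabilised allylic ylide with the enal forms C11=C12 as an E/Z mixture whose hindered (Z) isomer equilibrates thermally to the all-(E) polyene, and ethoxide in ethanol touches neither the free hydroxyl, the ethyl ester nor the C6–H.

**Step 9**
Reactants: 15 ethyl (2E,4E,6E,8E,10E,12E,14E,16E)-17-[(1R,4S)-4-hydroxy-2,6,6-trimethylcyclohex-2-en-1-yl]-2,6,11,15-tetramethylheptadeca-2,4,6,8,10,12,14,16-octaenoate
Product: 16 (2E,4E,6E,8E,10E,12E,14E,16E)-17-[(1R,4S)-4-hydroxy-2,6,6-trimethylcyclohex-2-en-1-yl]-2,6,11,15-tetramethylheptadeca-2,4,6,8,10,12,14,16-octaen-1-ol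
Conditions: i-Bu2AlH (3.5 equiv), CH2Cl2, −78 → −40 °C; aq. potassium sodium tartrate (KNaC4H4O6)
Reagents that add atoms: none
Why: Hydride reduction of the conjugated ester with i-Bu2AlH is 1,2-selective and stops at the allylic alcohol, leaving the polyene and both stereocentres untouched.

**Compound list**
1 | 4-oxoisophorone (2,6,6-trimethylcyclohex-2-ene-1,4-dione) | CC1=CC(=O)CC(C)(C)C1=O | starting material
2 | lithium 2,6,6-trimethyl-4-oxocyclohex-1-en-1-olate | [Li+].[O-]C1=C(C)CC(=O)CC1(C)C | intermediate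
3 | 2,6,6-trimethyl-4-oxocyclohex-1-en-1-yl trifluoromethanesulfonate | CC1=C(OS(=O)(=O)C(F)(F)F)C(C)(C)CC(=O)C1 | intermediate
4 | (2E)-3-methylpent-2-en-4-yn-1-ol | C#C/C(C)=C/CO | starting material
5 | (2E,4E)-3-methyl-5-(tributylstannyl)penta-2,4-dien-1-ol | CCCC[Sn](CCCC)(CCCC)/C=C/C(C)=C/CO | intermediate
6 | 4-[(1E,3E)-5-hydroxy-3-methylpenta-1,3-dien-1-yl]-3,5,5-trimethylcyclohex-3-en-1-one | CC1=C(/C=C/C(C)=C/CO)C(C)(C)CC(=O)C1 | intermediate
7 | (4R)-4-[(1E,3E)-5-hydroxy-3-methylpenta-1,3-dien-1-yl]-3,5,5-trimethylcyclohex-2-en-1-one | CC1=CC(=O)CC(C)(C)[C@H]1/C=C/C(C)=C/CO | intermediate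
8 | (4R)-4-[(1E,3E)-5-bromo-3-methylpenta-1,3-dien-1-yl]-3,5,5-trimethylcyclohex-2-en-1-one | CC1=CC(=O)CC(C)(C)[C@H]1/C=C/C(C)=C/CBr | intermediate
9 | [(2E,4E)-3-methyl-5-[(1R)-2,6,6-trimethyl-4-oxocyclohex-2-en-1-yl]penta-2,4-dien-1-yl]triphenylphosphonium bromide | CC1=CC(=O)CC(C)(C)[C@H]1/C=C/C(C)=C/C[P+](c1ccccc1)(c1ccccc1)c1ccccc1.[Br-] | intermediate
10 | [(2E,4E)-5-[(1R,4S)-4-hydroxy-2,6,6-trimethylcyclohex-2-en-1-yl]-3-methylpenta-2,4-dien-1-yl]triphenylphosphonium bromide | CC1=C[C@@H](O)CC(C)(C)[C@H]1/C=C/C(C)=C/C[P+](c1ccccc1)(c1ccccc1)c1ccccc1.[Br-] | intermediate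
11 | (2E,4E,6E)-2,7-dimethylocta-2,4,6-trienedial | O=C/C(C)=C/C=C/C=C(C)/C=O | starting material
12 | ethyl (2E)-4-(diethoxyphosphoryl)-2-methylbut-2-enoate | CCOC(=O)/C(C)=C/CP(=O)(OCC)OCC | starting material
13 | ethyl (2E,4E,6E,8E,10E)-2,6,11-trimethyl-12-oxododeca-2,4,6,8,10-pentaenoate | CCOC(=O)/C(C)=C/C=C/C(C)=C/C=C/C=C(C)/C=O | intermediate
14 | ethyl (2E,4E,6E,8E,10E,12Z,14E,16E)-17-[(1R,4S)-4-hydroxy-2,6,6-trimethylcyclohex-2-en-1-yl]-2,6,11,15-tetramethylheptadeca-2,4,6,8,10,12,14,16-octaenoate | CC1=C[C@@H](O)CC(C)(C)[C@H]1/C=C/C(C)=C/C=C\C(C)=C\C=C\C=C(C)\C=C\C=C(/C)C(=O)OCC | intermediate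
15 | ethyl (2E,4E,6E,8E,10E,12E,14E,16E)-17-[(1R,4S)-4-hydroxy-2,6,6-trimethylcyclohex-2-en-1-yl]-2,6,11,15-tetramethylheptadeca-2,4,6,8,10,12,14,16-octaenoate | CC1=C[C@@H](O)CC(C)(C)[C@H]1/C=C/C(C)=C/C=C/C(C)=C/C=C/C=C(C)/C=C/C=C(\C)C(=O)OCC | intermediate
16 | (2E,4E,6E,8E,10E,12E,14E,16E)-17-[(1R,4S)-4-hydroxy-2,6,6-trimethylcyclohex-2-en-1-yl]-2,6,11,15-tetramethylheptadeca-2,4,6,8,10,12,14,16-octaen-1-ol | CC1=C[C@@H](O)CC(C)(C)[C@H]1/C=C/C(C)=C/C=C/C(C)=C/C=C/C=C(C)/C=C/C=C(\C)CO | target

**Step count**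
Total: 9 steps. Longest linear sequence: 7 steps (1, 3, 4, 5, 6, 8, 9).

**Three steps most likely to fail**

Step 4 (the proposed new isomerisation). The two pseudo-enantiomers of the amine would deliver the proton to opposite faces; one is chosen so that the (R) centre is formed. The ee may erode through reversible C6 deprotonation, or the proton may go further along the triene. The fallback uses known chemistry, sets out from 6 and returns at 7. Compound 6 is isomerised with DBU (5 mol%, CH2Cl2, 25 °C), the ordinary base-mediated β,γ to α,β shift, to the racemic enone. The racemate is resolved by preparative chiral SFC to give 7. The unwanted enantiomer (4S)-4-[(1E,3E)-5-hydroxy-3-methylpenta-1,3-dien-1-yl]-3,5,5-trimethylcyclohex-2-en-1-one F4 is put back into the DBU equilibration, since its C6–H is labile to base, and recycled.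

Step 1. The borohydride may attack the unhindered C4 carbonyl 1,2, or the keto enolate may scramble before it is trapped. The fallback sets out from 1 and returns at 3. Compound 1 is ketalised at the unhindered C4 carbonyl (ethylene glycol, TsOH, toluene, Dean–Stark) to 7,9,9-trimethyl-1,4-dioxaspiro[4.5]dec-6-en-8-one F1. Its single enone is reduced 1,4 with LiBH(s-Bu)3 to lithium 7,9,9-trimethyl-1,4-dioxaspiro[4.5]dec-7-en-8-olate F2, which is trapped with PhNTf2 as 7,9,9-trimethyl-1,4-dioxaspiro[4.5]dec-7-en-8-yl trifluoromethanesulfonate F3. Acid hydrolysis of the ketal (TsOH, acetone/water, 25 °C) then gives 3; the double bond cannot move into conjugation at this stage because it carries the triflate.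

Step 6. The preferred half-chair may bias hydride delivery towards the face that gives the trans alcohol and so work against the catalyst, and the bromide salt may slow the ruthenium catalyst. The fallback sets out from 7 and returns at 10. The ketone is reduced before the salt is made, with a screened (S)-selective ketoreductase (NADPH, glucose/glucose dehydrogenase recycling, phosphate buffer/DMSO, 30 °C), to (1S,4R)-4-[(1E,3E)-5-hydroxy-3-methylpenta-1,3-dien-1-yl]-3,5,5-trimethylcyclohex-2-en-1-ol F5; at this neutral stage any trans diastereomer is removed on silica. A primary-selective Appel bromination (CBr4, PPh3, 2,6-lutidine, CH2Cl2, −30 °C) gives (1S,4R)-4-[(1E,3E)-5-bromo-3-methylpenta-1,3-dien-1-yl]-3,5,5-trimethylcyclohex-2-en-1-ol F6, which is quaternised in the same flask with PPh3 to 10.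

**Further compounds**
F1 | step 1 | 7,9,9-trimethyl-1,4-dioxaspiro[4.5]dec-6-en-8-one | CC1=CC2(CC(C)(C)C1=O)OCCO2
F2 | step 1 | lithium 7,9,9-trimethyl-1,4-dioxaspiro[4.5]dec-7-en-8-olate | [Li+].[O-]C1=C(C)CC2(CC1(C)C)OCCO2
F3 | step 1 | 7,9,9-trimethyl-1,4-dioxaspiro[4.5]dec-7-en-8-yl trifluoromethanesulfonate | CC1=C(OS(=O)(=O)C(F)(F)F)C(C)(C)CC2(C1)OCCO2
F4 | step 4 | (4S)-4-[(1E,3E)-5-hydroxy-3-methylpenta-1,3-dien-1-yl]-3,5,5-trimethylcyclohex-2-en-1-one | CC1=CC(=O)CC(C)(C)[C@@H]1/C=C/C(C)=C/CO
F5 | step 6 | (1S,4R)-4-[(1E,3E)-5-hydroxy-3-methylpenta-1,3-dien-1-yl]-3,5,5-trimethylcyclohex-2-en-1-ol | CC1=C[C@@H](O)CC(C)(C)[C@H]1/C=C/C(C)=C/CO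
F6 | step 6 | (1S,4R)-4-[(1E,3E)-5-bromo-3-methylpenta-1,3-dien-1-yl]-3,5,5-trimethylcyclohex-2-en-1-ol | CC1=C[C@@H](O)CC(C)(C)[C@H]1/C=C/C(C)=C/CBr
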